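**Plan**

- Numbering: C7 is the oxolane carbon bearing ring A (3-hydroxy-4,5-dimethoxyphenyl), C8 and C8' are the two methyl-bearing ring carbons, and C7' is the oxolane carbon bearing ring B (3,4,5-trimethoxyphenyl).
- Cuts: first C7'–ring B (aryllithium plus lactone carbonyl); then, in a butenolide, C8–CH3, C8'–C7' and C7'–O (methyl Grignard, CO2, lactonisation); then C7–C8 (propynyl Grignard plus aldehyde).
- Enabling feature: the ring chain C7–C8(CH3)–C8'(CH3)–C7' is an aryl but-2-ynyl carbinol plus one methyl (on C8) and one carboxyl carbon (C7'). The tetrasubstituted C8=C8' alkene of the resulting butenolide ring can only be hydrogenated to cis methyls.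
- Forward: ring A aldehyde, propargylic alcohol, butenolide (the five ring atoms of the oxolane first appear here as a lactone ring), all-cis lactone, addition of ring B, reduction of the hemiketal to the oxolane, equilibration, desilylation.
- Stereochemistry: C7 comes from a Corey–Bakshi–Shibata reduction; C8 and C8' come from hydrogenation anti to ring A; C7 and C7' are finally set by acid equilibration to aryl-trans-to-methyl. C7 is therefore made with the spatial sense opposite to the target and inverted at the end.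

Key step: step 5

Remark: step 8 is expected to give mainly the all-cis oxolane; whatever mixture of benzylic epimers forms there converges in step 9, which equilibrates both benzylic carbons.

**Step 1**
Reactants: 1 3-hydroxy-4,5-dimethoxybenzaldehyde; 2 chlorotriisopropylsilane
Product: 3 3,4-dimethoxy-5-(triisopropylsilyloxy)benzaldehyde
Conditions: TIPSCl, imidazole, DMF, rt
Reagents that add atoms: chlorotriisopropylsilane (2), CC(C)[Si](Cl)(C(C)C)C(C)C
Why: Standard silylation of a phenol; the triisopropylsilyl ether is chosen because it should withstand Grignard and aryllithium reagents, hydrogenation over rhodium (which could saturate a benzyl ether) and BF3 at low temperature.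

**Step 2**
Reactants: 3 3,4-dimethoxy-5-(triisopropylsilyloxy)benzaldehyde; 4 1-propynylmagnesium bromide
Product: 5 rac-1-[3,4-dimethoxy-5-(triisopropylsilyloxy)phenyl]but-2-yn-1-ol
Conditions: propynylmagnesium bromide, THF, 0 °C; then H2O
Reagents that add atoms: 1-propynylmagnesium bromide (4), CC#C[Mg]Br
Why: Grignard 1,2-addition of an alkynyl nucleophile to an aryl aldehyde forms the C7–C8 bond; the carbinol is racemic and is erased in step 3.

**Step 3**
Reactants: 5 rac-1-[3,4-dimethoxy-5-(triisopropylsilyloxy)phenyl]but-2-yn-1-ol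
Product: 6 1-[3,4-dimethoxy-5-(triisopropylsilyloxy)phenyl]but-2-yn-1-one
Conditions: MnO2, CH2Cl2, rt
Reagents that add atoms: none
Why: MnO2 oxidation of a doubly activated (benzylic and propargylic) alcohol should give the ynone without touching the silyl ether or the alkyne.

**Step 4**
Reactants: 6 1-[3,4-dimethoxy-5-(triisopropylsilyloxy)phenyl]but-2-yn-1-one
Product: 7 (S)-1-[3,4-dimethoxy-5-(triisopropylsilyloxy)phenyl]but-2-yn-1-ol
Conditions: (S)-2-methyl-CBS-oxazaborolidine (0.5 equiv), BH3·SMe2, THF, −30 °C; MeOH quench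
Reagents that add atoms: none
Why: Corey–Bakshi–Shibata reduction, with the aryl ring as the large and the linear propynyl group as the small ketone substituent; the (S)-oxazaborolidine–borane complex should deliver hydride to the face that gives the (S)-carbinol at C7 (same spatial sense as acetophenone to (R)-1-phenylethanol, the descriptor differing because propynyl outranks aryl).

**Step 5**
Reactants: 7 (S)-1-[3,4-dimethoxy-5-(triisopropylsilyloxy)phenyl]but-2-yn-1-ol; 8 methylmagnesium bromide; 9 carbon dioxide
Product: 12 (5S)-5-[3,4-dimethoxy-5-(triisopropylsilyloxy)phenyl]-3,4-dimethylfuran-2(5H)-one, via magnesium alkenyl alkoxide chelate 10 (not isolated), via Z-hydroxy acid 11 (not isolated)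
Conditions: MeMgBr (5 equiv), CuI (20 mol %), Et2O–toluene, −20 °C → rt; CO2 (1 atm), −20 °C → rt; 2 M HCl, 0 °C → rt
Reagents that add atoms: methylmagnesium bromide (8), C[Mg]Br; carbon dioxide (9), O=C=O
Why: MeMgBr first forms the magnesium alkoxide of 7, and the methylcopper species made from CuI then adds across the alkyne in anti fashion, with methyl on the proximal carbon C8 and the metal on the distal carbon C8', which the alkoxide holds in the five-membered oxamagnesacycle 10. CO2 inserts into the C8'–Mg bond with retention of alkene geometry, so the new carboxyl carbon C7' sits cis to the carbinol, and on acidification the Z-hydroxy acid 11 lactonises. The closest known reaction type is the copper-catalysed hydroxyl-directed anti-carbomagnesiation of propargylic alcohols with CO2 trapping to butenolides. The lactone ring (O, C7, C8, C8', C7') closes by 5-exo-trig attack of the C7 hydroxyl on the carboxyl carbon (acyl substitution, C7'–O bond). No stereocentre is made: C7 is not touched and keeps its configuration, and the tetrasubstituted ring alkene stores the cis relation of the two methyls for step 6. The step needs proximal-methyl regioselectivity and anti addition, both secured by alkoxide chelation, and an acidic work-up free of amine or alkoxide base so that the acidic C7–H of the butenolide is not removed.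

**Step 6**
Reactants: 12 (5S)-5-[3,4-dimethoxy-5-(triisopropylsilyloxy)phenyl]-3,4-dimethylfuran-2(5H)-one
Product: 13 (3R,4S,5R)-5-[3,4-dimethoxy-5-(triisopropylsilyloxy)phenyl]-3,4-dimethyloxolan-2-one
Conditions: H2 (50 bar), 5% Rh/Al2O3, EtOAc, rt
Reagents that add atoms: none
Why: Heterogeneous syn-hydrogenation of the tetrasubstituted butenolide alkene; the flat ring should adsorb by the face opposite the C7 aryl, so both hydrogens arrive anti to ring A and C8 (S) and C8' (R) are set with both methyls cis to the aryl (all-cis lactone). Rhodium is used instead of palladium to spare the benzylic lactone C–O bond; the C7 descriptor changes from S to R only because the ranking of its neighbours changes.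

**Step 7**
Reactants: 13 (3R,4S,5R)-5-[3,4-dimethoxy-5-(triisopropylsilyloxy)phenyl]-3,4-dimethyloxolan-2-one; 14 5-bromo-1,2,3-trimethoxybenzene
Product: 16 (3R,4S,5R)-5-[3,4-dimethoxy-5-(triisopropylsilyloxy)phenyl]-3,4-dimethyl-2-(3,4,5-trimethoxyphenyl)oxolan-2-ol, via 3,4,5-trimethoxyphenyllithium 15 (not isolated)
Conditions: 14, n-BuLi, THF, −78 °C; then 13, −78 °C; then H2O
Reagents that add atoms: 5-bromo-1,2,3-trimethoxybenzene (14), COc1cc(Br)cc(OC)c1OC
Why: Bromine–lithium exchange followed by 1,2-addition of the aryllithium to the lactone carbonyl forms the C7'–ring B bond; at −78 °C the tetrahedral lithium alkoxide should persist, so a single addition gives the cyclic hemiketal (anomer mixture, in equilibrium with the open hydroxy ketone).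

**Step 8**
Reactants: 16 (3R,4S,5R)-5-[3,4-dimethoxy-5-(triisopropylsilyloxy)phenyl]-3,4-dimethyl-2-(3,4,5-trimethoxyphenyl)oxolan-2-ol
Product: 17 (2R,3S,4R,5S)-2-[3,4-dimethoxy-5-(triisopropylsilyloxy)phenyl]-3,4-dimethyl-5-(3,4,5-trimethoxyphenyl)oxolane
Conditions: Et3SiH (3 equiv), BF3·OEt2 (2 equiv), CH2Cl2, −78 °C
Reagents that add atoms: none
Why: Ionic hydrogenation (reductive deoxygenation) of a cyclic hemiketal: BF3 ionises C7'–OH to the aryl-stabilised oxocarbenium ion and Et3SiH should transfer hydride to the face anti to the three cis substituents, placing ring B cis to the C8' methyl (all-cis oxolane, C7' S); the low temperature keeps the silane from cleaving the benzylic ether.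

**Step 9**
Reactants: 17 (2R,3S,4R,5S)-2-[3,4-dimethoxy-5-(triisopropylsilyloxy)phenyl]-3,4-dimethyl-5-(3,4,5-trimethoxyphenyl)oxolane
Product: 18 (2S,3S,4R,5R)-2-[3,4-dimethoxy-5-(triisopropylsilyloxy)phenyl]-3,4-dimethyl-5-(3,4,5-trimethoxyphenyl)oxolane
Conditions: CF3CO2H, CH2Cl2, 0 °C → rt, stopped at equilibrium
Reagents that add atoms: none
Why: Acid-mediated benzylic epimerisation of a 2,5-diaryloxolane under thermodynamic control: each benzylic C–O bond ionises reversibly to a para-methoxy-stabilised benzylic cation that recloses, and the equilibrium should settle on the isomer with each aryl trans to its neighbouring methyl, inverting C7 (R to S) and C7' (S to R); C8 and C8' are not benzylic and should stay fixed.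

**Step 10**
Reactants: 18 (2S,3S,4R,5R)-2-[3,4-dimethoxy-5-(triisopropylsilyloxy)phenyl]-3,4-dimethyl-5-(3,4,5-trimethoxyphenyl)oxolane
Product: 19 5-[(2S,3S,4R,5R)-3,4-dimethyl-5-(3,4,5-trimethoxyphenyl)oxolan-2-yl]-2,3-dimethoxyphenol
Conditions: Bu4NF, THF, 0 °C; then H2O
Reagents that add atoms: none
Why: Fluoride-induced cleavage of the aryl silyl ether frees the phenol under conditions that leave the oxolane and its four stereocentres untouched.

**Compound list**

1 | 3-hydroxy-4,5-dimethoxybenzaldehyde | COc1cc(C=O)cc(O)c1OC | starting material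
2 | chlorotriisopropylsilane | CC(C)[Si](Cl)(C(C)C)C(C)C | starting material
3 | 3,4-dimethoxy-5-(triisopropylsilyloxy)benzaldehyde | COc1cc(C=O)cc(O[Si](C(C)C)(C(C)C)C(C)C)c1OC | intermediate
4 | 1-propynylmagnesium bromide | CC#C[Mg]Br | starting material
5 | rac-1-[3,4-dimethoxy-5-(triisopropylsilyloxy)phenyl]but-2-yn-1-ol | COc1cc(C(O)C#CC)cc(O[Si](C(C)C)(C(C)C)C(C)C)c1OC | intermediate
6 | 1-[3,4-dimethoxy-5-(triisopropylsilyloxy)phenyl]but-2-yn-1-one | COc1cc(C(=O)C#CC)cc(O[Si](C(C)C)(C(C)C)C(C)C)c1OC | intermediate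
7 | (S)-1-[3,4-dimethoxy-5-(triisopropylsilyloxy)phenyl]but-2-yn-1-ol | COc1cc([C@H](O)C#CC)cc(O[Si](C(C)C)(C(C)C)C(C)C)c1OC | intermediate
8 | methylmagnesium bromide | C[Mg]Br | starting material
9 | carbon dioxide | O=C=O | starting material
10 | (5S)-5-[3,4-dimethoxy-5-(triisopropylsilyloxy)phenyl]-3,4-dimethyl-2,5-dihydro-1,2-oxamagnesole (ring O–Mg–C8'=C8–C7; not isolated) | COc1cc([C@@H]2O[Mg]C(C)=C2C)cc(O[Si](C(C)C)(C(C)C)C(C)C)c1OC | intermediate
11 | (2Z,4S)-4-[3,4-dimethoxy-5-(triisopropylsilyloxy)phenyl]-4-hydroxy-2,3-dimethylbut-2-enoic acid (not isolated) | COc1cc([C@H](O)/C(C)=C(C)\C(=O)O)cc(O[Si](C(C)C)(C(C)C)C(C)C)c1OC | intermediate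
12 | (5S)-5-[3,4-dimethoxy-5-(triisopropylsilyloxy)phenyl]-3,4-dimethylfuran-2(5H)-one | COc1cc([C@@H]2OC(=O)C(C)=C2C)cc(O[Si](C(C)C)(C(C)C)C(C)C)c1OC | intermediate
13 | (3R,4S,5R)-5-[3,4-dimethoxy-5-(triisopropylsilyloxy)phenyl]-3,4-dimethyloxolan-2-one (all-cis) | COc1cc([C@@H]2OC(=O)[C@H](C)[C@@H]2C)cc(O[Si](C(C)C)(C(C)C)C(C)C)c1OC | intermediate
14 | 5-bromo-1,2,3-trimethoxybenzene | COc1cc(Br)cc(OC)c1OC | starting material
15 | 3,4,5-trimethoxyphenyllithium (not isolated) | COc1cc([Li])cc(OC)c1OC | intermediate
16 | (3R,4S,5R)-5-[3,4-dimethoxy-5-(triisopropylsilyloxy)phenyl]-3,4-dimethyl-2-(3,4,5-trimethoxyphenyl)oxolan-2-ol (anomer mixture) | COc1cc([C@@H]2OC(O)(c3cc(OC)c(OC)c(OC)c3)[C@H](C)[C@@H]2C)cc(O[Si](C(C)C)(C(C)C)C(C)C)c1OC | intermediate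
17 | (2R,3S,4R,5S)-2-[3,4-dimethoxy-5-(triisopropylsilyloxy)phenyl]-3,4-dimethyl-5-(3,4,5-trimethoxyphenyl)oxolane (all-cis) | COc1cc([C@@H]2O[C@H](c3cc(OC)c(OC)c(OC)c3)[C@H](C)[C@@H]2C)cc(O[Si](C(C)C)(C(C)C)C(C)C)c1OC | intermediate
18 | (2S,3S,4R,5R)-2-[3,4-dimethoxy-5-(triisopropylsilyloxy)phenyl]-3,4-dimethyl-5-(3,4,5-trimethoxyphenyl)oxolane | COc1cc([C@H]2O[C@@H](c3cc(OC)c(OC)c(OC)c3)[C@H](C)[C@@H]2C)cc(O[Si](C(C)C)(C(C)C)C(C)C)c1OC | intermediate
19 | 5-[(2S,3S,4R,5R)-3,4-dimethyl-5-(3,4,5-trimethoxyphenyl)oxolan-2-yl]-2,3-dimethoxyphenol | COc1cc([C@H]2O[C@@H](c3cc(OC)c(OC)c(OC)c3)[C@H](C)[C@@H]2C)cc(O)c1OC | target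

**Step count**

Total steps: 10. Longest linear sequence: 10 steps (1 to 19); 14 is bought and enters in step 7.

**Steps most likely to fail**

Step 9. The ring-opened benzylic cation may be captured irreversibly by the other electron-rich arene (Friedel–Crafts closure to an aryltetralin). It may also lose a proton and scramble C8, or the inversion at C7 may stall short of equilibrium. The fallback replaces equilibration by an SN2 inversion and an anti-selective arylation; it sets out from 13 and comes back at 18. Lactone 13 is saponified (LiOH, THF–H2O, careful acidification at 0 °C) to (2R,3S,4R)-4-[3,4-dimethoxy-5-(triisopropylsilyloxy)phenyl]-4-hydroxy-2,3-dimethylbutanoic acid F1. Mitsunobu lactonisation (PPh3, diisopropyl azodicarboxylate, THF) recloses it with inversion at the carbinol carbon to (3R,4S,5S)-5-[3,4-dimethoxy-5-(triisopropylsilyloxy)phenyl]-3,4-dimethyloxolan-2-one F2, in which ring A is already trans to the C8 methyl. Reduction with i-Bu2AlH (CH2Cl2, −78 °C) gives (3R,4S,5S)-5-[3,4-dimethoxy-5-(triisopropylsilyloxy)phenyl]-3,4-dimethyloxolan-2-ol F3. Benzenesulfinic acid with CaCl2 in CH2Cl2 converts it into (3R,4S,5S)-5-[3,4-dimethoxy-5-(triisopropylsilyloxy)phenyl]-3,4-dimethyl-2-(phenylsulfonyl)oxolane F4. 3,4,5-Trimethoxyphenylmagnesium bromide (from 14 and Mg) with ZnBr2 in THF then displaces the sulfinate through the oxocarbenium ion, the aryl entering anti to the C8' methyl, which should give 18 directly.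

Step 6. The benzylic lactone C–O bond may be hydrogenolysed, the alkene may migrate towards the aryl with loss of the C7 configuration, or the facial bias may be too small on the hindered tetrasubstituted alkene. The fallback is a carboxylate-directed homogeneous hydrogenation of the ring-opened acid under catalyst control; it sets out from 11 and comes back at 13. The carboxylation mixture of step 5 is quenched with aqueous Na2CO3 instead of acid and sodium (2Z,4S)-4-[3,4-dimethoxy-5-(triisopropylsilyloxy)phenyl]-4-hydroxy-2,3-dimethylbut-2-enoate F5 is isolated. Hydrogenation with Ru(OAc)2(BINAP) (the antipode matched to the carbinol centre, found by running both; H2 100 bar, MeOH) should add hydrogen syn to give sodium (2R,3S,4R)-4-[3,4-dimethoxy-5-(triisopropylsilyloxy)phenyl]-4-hydroxy-2,3-dimethylbutanoate F6. Acidification with HCl lactonises it to 13.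

Step 5. Transfer of the methyl group to the internal alkyne may be sluggish, the alkenylmagnesium may isomerise and erode the anti geometry, or protonation may outrun carboxylation. The fallback builds the same butenolide from an ynoate that already carries the carboxyl carbon; it sets out from 3 and comes back at 12. Asymmetric addition of methyl propiolate to 3 (Me2Zn, the ProPhenol ligand antipode that gives the S carbinol, toluene, 0 °C) gives methyl (4S)-4-[3,4-dimethoxy-5-(triisopropylsilyloxy)phenyl]-4-hydroxybut-2-ynoate F7. Syn-carbocupration with Me2CuLi (THF, −78 °C) places a methyl on C8 with the ester cis to the carbinol, and the alkenylcopper is methylated at C8' with MeI. A cold acidic quench and lactonisation with loss of methanol should give 12.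

**Further compounds**

F1 | step 9 | (2R,3S,4R)-4-[3,4-dimethoxy-5-(triisopropylsilyloxy)phenyl]-4-hydroxy-2,3-dimethylbutanoic acid | COc1cc([C@H](O)[C@@H](C)[C@@H](C)C(=O)O)cc(O[Si](C(C)C)(C(C)C)C(C)C)c1OC
F2 | step 9 | (3R,4S,5S)-5-[3,4-dimethoxy-5-(triisopropylsilyloxy)phenyl]-3,4-dimethyloxolan-2-one | COc1cc([C@H]2OC(=O)[C@H](C)[C@@H]2C)cc(O[Si](C(C)C)(C(C)C)C(C)C)c1OC
F3 | step 9 | (3R,4S,5S)-5-[3,4-dimethoxy-5-(triisopropylsilyloxy)phenyl]-3,4-dimethyloxolan-2-ol | COc1cc([C@H]2OC(O)[C@H](C)[C@@H]2C)cc(O[Si](C(C)C)(C(C)C)C(C)C)c1OC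
F4 | step 9 | (3R,4S,5S)-5-[3,4-dimethoxy-5-(triisopropylsilyloxy)phenyl]-3,4-dimethyl-2-(phenylsulfonyl)oxolane | COc1cc([C@H]2OC(S(=O)(=O)c3ccccc3)[C@H](C)[C@@H]2C)cc(O[Si](C(C)C)(C(C)C)C(C)C)c1OC
F5 | step 6 | sodium (2Z,4S)-4-[3,4-dimethoxy-5-(triisopropylsilyloxy)phenyl]-4-hydroxy-2,3-dimethylbut-2-enoate | COc1cc([C@H](O)/C(C)=C(C)\C(=O)[O-])cc(O[Si](C(C)C)(C(C)C)C(C)C)c1OC.[Na+]
F6 | step 6 | sodium (2R,3S,4R)-4-[3,4-dimethoxy-5-(triisopropylsilyloxy)phenyl]-4-hydroxy-2,3-dimethylbutanoate | COc1cc([C@H](O)[C@@H](C)[C@@H](C)C(=O)[O-])cc(O[Si](C(C)C)(C(C)C)C(C)C)c1OC.[Na+]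
F7 | step 5 | methyl (4S)-4-[3,4-dimethoxy-5-(triisopropylsilyloxy)phenyl]-4-hydroxybut-2-ynoate | COC(=O)C#C[C@@H](O)c1cc(OC)c(OC)c(O[Si](C(C)C)(C(C)C)C(C)C)c1
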